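**Retrosynthetic overview**
1. Target 12 comes from the (2S)-flavanone 11 by removal of four MOM ethers.
2. Ring C is the only ring that is made (rings A and B are bought as arenes). It is closed from chalcone 10 by forming the O1–C2 bond in an enantioselective oxa-Michael addition that sets C2.
3. Chalcone 10 comes from a Claisen–Schmidt union of ring A ketone 4 and ring B aldehyde 9.
4. Ketone 4 comes from phloroacetophenone 1 by C-prenylation, then bis-MOM protection that leaves only the OH next to the prenyl group free (this directs closure to the 8-prenyl, not the 6-prenyl, chromanone).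
5. Aldehyde 9 comes from 2,4-dihydroxybenzaldehyde 5 by 4-O-prenylation and 2-O-MOM protection, aromatic Claisen shift to C5 (gives the 1,1-dimethylallyl group), then MOM capping.

Assumption: the SMILES is read as the (2S)-flavanone; which antipode of catalyst A gives 2S is fixed by one calibration run against the racemate, and either one can be made from tert-leucine.

Catalyst A (step 6, prepared separately, not counted; its configuration is not encoded in the SMILES): 1-[3,5-bis(trifluoromethyl)phenyl]-3-(3,3-dimethyl-1-{[tris(4-methoxyphenyl)-λ5-phosphanylidene]amino}butan-2-yl)thiourea, SMILES COc1ccc(cc1)P(=NCC(NC(=S)Nc1cc(cc(c1)C(F)(F)F)C(F)(F)F)C(C)(C)C)(c1ccc(OC)cc1)c1ccc(OC)cc1.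

**Route**

Step 1
Reactants: 1 2,4,6-trihydroxyacetophenone; 2 prenyl bromide (1-bromo-3-methylbut-2-ene)
Product: 3 1-[2,4,6-trihydroxy-3-(3-methylbut-2-en-1-yl)phenyl]ethan-1-one
Conditions: 2 (1.0 equiv), 10% aq KOH, 0 °C, 2 h; then dil. HCl
Reagents that add atoms: none
Why: Friedel–Crafts-type C-alkylation of the phloroglucinol phenoxide; in water the oxygens are solvated, so the allylic bromide is attacked by ring carbon C3 (C3 and C5 are equivalent), giving the mono-C-prenyl ketone in moderate yield.

Step 2
Reactants: 3 1-[2,4,6-trihydroxy-3-(3-methylbut-2-en-1-yl)phenyl]ethan-1-one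
Product: 4 1-[2-hydroxy-4,6-bis(methoxymethoxy)-3-(3-methylbut-2-en-1-yl)phenyl]ethan-1-one
Conditions: MOMCl (2.2 equiv), i-Pr2NEt, CH2Cl2, 0 °C to rt
Reagents that add atoms: chloromethyl methyl ether (MOMCl), COCCl
Why: Williamson-type O-alkylation under weak-base control; the para-OH and the less hindered ortho-OH (C6) are etherified, while the 2-OH, wedged between acetyl and prenyl and held in the C=O hydrogen bond, stays free.

Step 3
Reactants: 5 2,4-dihydroxybenzaldehyde; 2 prenyl bromide
Product: 7 2-(methoxymethoxy)-4-[(3-methylbut-2-en-1-yl)oxy]benzaldehyde, via 2-hydroxy-4-[(3-methylbut-2-en-1-yl)oxy]benzaldehyde 6 (not isolated)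
Conditions: 2 (1.05 equiv), K2CO3, acetone, rt; then MOMCl, K2CO3, reflux (one pot)
Reagents that add atoms: chloromethyl methyl ether (MOMCl), COCCl
Why: Sequential Williamson etherification; the non-chelated, more acidic 4-OH is alkylated first at rt, then the chelated 2-OH is capped by MOMCl at reflux, which removes the hydrogen bond that would steer the later Claisen shift to C3.

Step 4
Reactants: 7 2-(methoxymethoxy)-4-[(3-methylbut-2-en-1-yl)oxy]benzaldehyde
Product: 9 2,4-bis(methoxymethoxy)-5-(2-methylbut-3-en-2-yl)benzaldehyde, via 4-hydroxy-2-(methoxymethoxy)-5-(2-methylbut-3-en-2-yl)benzaldehyde 8 (not isolated)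
Conditions: PhNEt2, 190 °C (sealed tube), 2–3 h; cool to 0 °C, then i-Pr2NEt, MOMCl, CH2Cl2, 0 °C to rt (one pot)
Reagents that add atoms: chloromethyl methyl ether (MOMCl), COCCl
Why: Aromatic Claisen rearrangement ([3,3]-sigmatropic shift with allyl inversion) puts the 1,1-dimethylallyl group on C5, the ortho position para to the 2-OMOM donor and not flanked by a second substituent (C3 lies between two oxygens, the para position carries CHO); immediate MOM capping of the new phenol suppresses abnormal-Claisen and cyclisation side reactions.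

Step 5
Reactants: 4 1-[2-hydroxy-4,6-bis(methoxymethoxy)-3-(3-methylbut-2-en-1-yl)phenyl]ethan-1-one; 9 2,4-bis(methoxymethoxy)-5-(2-methylbut-3-en-2-yl)benzaldehyde
Product: 10 (2E)-3-[2,4-bis(methoxymethoxy)-5-(2-methylbut-3-en-2-yl)phenyl]-1-[2-hydroxy-4,6-bis(methoxymethoxy)-3-(3-methylbut-2-en-1-yl)phenyl]prop-2-en-1-one
Conditions: KOH (50% aq), EtOH, 0 °C to rt, 36 h; cold aq NH4Cl to pH 7
Reagents that add atoms: none
Why: Claisen–Schmidt (crossed aldol) condensation of the methyl ketone enolate with the non-enolisable aldehyde, followed by E1cB dehydration, gives the E-enone; in strong base the phenoxide chalcone does not ring-close.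

Step 6
Reactants: 10 (2E)-3-[2,4-bis(methoxymethoxy)-5-(2-methylbut-3-en-2-yl)phenyl]-1-[2-hydroxy-4,6-bis(methoxymethoxy)-3-(3-methylbut-2-en-1-yl)phenyl]prop-2-en-1-one
Product: 11 (2S)-2-[2,4-bis(methoxymethoxy)-5-(2-methylbut-3-en-2-yl)phenyl]-5,7-bis(methoxymethoxy)-8-(3-methylbut-2-en-1-yl)-2,3-dihydro-4H-chromen-4-one
Conditions: catalyst A (10 mol %; the antipode that gives 11), PhMe (0.05 M), −20 °C; AcOH quench at −20 °C, silica plug
Reagents that add atoms: none
Why: Proposed new method: enantioselective 6-endo-trig oxa-Michael ring closure of an unactivated, electron-rich 2'-hydroxychalcone by a bifunctional iminophosphorane–thiourea catalyst; the iminophosphorane ionises the chelated 2'-OH to a tight chiral phenoxide/iminophosphoranium ion pair while the thiourea N–H pair binds and activates the enone carbonyl, the tert-butyl group shields one face of the s-cis enone so that the phenoxide adds to C-β to set C2 as S, and the enolate is then protonated by P–N–H+; product 11 has no acidic O–H and its C3–H is much less acidic than the starting phenol, so retro-oxa-Michael (E1cB) racemisation should be slow at −20 °C, and the 6'-OMOM group makes closure strongly favoured; closest known reaction types are the cinchona-thiourea oxa-Michael cyclisation of alkylidene β-ketoesters to 3-carboxyflavanones and iminophosphorane-catalysed intramolecular oxa-Michael additions of alcohols to unsaturated esters and amides, neither shown for a simple 2'-hydroxychalcone lacking an α-activating group.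

Step 7
Reactants: 11 (2S)-2-[2,4-bis(methoxymethoxy)-5-(2-methylbut-3-en-2-yl)phenyl]-5,7-bis(methoxymethoxy)-8-(3-methylbut-2-en-1-yl)-2,3-dihydro-4H-chromen-4-one
Product: 12 (2S)-2-[2,4-dihydroxy-5-(2-methylbut-3-en-2-yl)phenyl]-5,7-dihydroxy-8-(3-methylbut-2-en-1-yl)-2,3-dihydro-4H-chromen-4-one (AChE-IN-17)
Conditions: 3 M aq HCl/MeOH (1:5), 40 °C, 1–2 h
Reagents that add atoms: none
Why: Acid-catalysed acetal exchange (MOM ether solvolysis) in methanol; both alkenes and the C2 stereocentre should survive dilute acid at 40 °C, since flavanone racemisation is base-promoted.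

**Compound list**
1 | 2,4,6-trihydroxyacetophenone | CC(=O)c1c(O)cc(O)cc1O | starting material
2 | prenyl bromide (1-bromo-3-methylbut-2-ene) | CC(C)=CCBr | starting material
3 | 1-[2,4,6-trihydroxy-3-(3-methylbut-2-en-1-yl)phenyl]ethan-1-one | CC(=O)c1c(O)cc(O)c(CC=C(C)C)c1O | intermediate
4 | 1-[2-hydroxy-4,6-bis(methoxymethoxy)-3-(3-methylbut-2-en-1-yl)phenyl]ethan-1-one | CC(=O)c1c(O)c(CC=C(C)C)c(OCOC)cc1OCOC | intermediate
5 | 2,4-dihydroxybenzaldehyde | O=Cc1ccc(O)cc1O | starting material
6 | 2-hydroxy-4-[(3-methylbut-2-en-1-yl)oxy]benzaldehyde | O=Cc1ccc(OCC=C(C)C)cc1O | intermediate (not isolated)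
7 | 2-(methoxymethoxy)-4-[(3-methylbut-2-en-1-yl)oxy]benzaldehyde | COCOc1cc(OCC=C(C)C)ccc1C=O | intermediate
8 | 4-hydroxy-2-(methoxymethoxy)-5-(2-methylbut-3-en-2-yl)benzaldehyde | C=CC(C)(C)c1cc(C=O)c(OCOC)cc1O | intermediate (not isolated)
9 | 2,4-bis(methoxymethoxy)-5-(2-methylbut-3-en-2-yl)benzaldehyde | C=CC(C)(C)c1cc(C=O)c(OCOC)cc1OCOC | intermediate
10 | (2E)-3-[2,4-bis(methoxymethoxy)-5-(2-methylbut-3-en-2-yl)phenyl]-1-[2-hydroxy-4,6-bis(methoxymethoxy)-3-(3-methylbut-2-en-1-yl)phenyl]prop-2-en-1-one | C=CC(C)(C)c1cc(/C=C/C(=O)c2c(O)c(CC=C(C)C)c(OCOC)cc2OCOC)c(OCOC)cc1OCOC | intermediate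
11 | (2S)-2-[2,4-bis(methoxymethoxy)-5-(2-methylbut-3-en-2-yl)phenyl]-5,7-bis(methoxymethoxy)-8-(3-methylbut-2-en-1-yl)-2,3-dihydro-4H-chromen-4-one | C=CC(C)(C)c1cc([C@@H]2CC(=O)c3c(OCOC)cc(OCOC)c(CC=C(C)C)c3O2)c(OCOC)cc1OCOC | intermediate
12 | (2S)-2-[2,4-dihydroxy-5-(2-methylbut-3-en-2-yl)phenyl]-5,7-dihydroxy-8-(3-methylbut-2-en-1-yl)-2,3-dihydro-4H-chromen-4-one | C=CC(C)(C)c1cc([C@@H]2CC(=O)c3c(O)cc(O)c(CC=C(C)C)c3O2)c(O)cc1O | target

**Step count**
Total: 7 steps. Longest linear sequence: 5 steps (1 → 3 → 4 → 10 → 11 → 12; the ring B branch 5 → 7 → 9 → 10 → 11 → 12 is equally long).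

**Three steps most likely to fail**

The new ring closure (step 6) is the least certain: the enone is deactivated by the dialkoxyaryl group, and any reversibility erodes the ee. The fallback uses known chemistry and sets out from 10. Heating 10 with NaOAc in EtOH at reflux gives the racemic tetra-MOM flavanone F1. F1 is then resolved kinetically by asymmetric transfer hydrogenation with RuCl[(R,R)-TsDPEN](p-cymene) in HCO2H/Et3N (5:2)/EtOAc at rt, run to about 55% conversion. By the usual sense of this catalyst the (2R)-ketone is reduced to the cis-(2R,4R)-flavan-4-ol F2, and the unreacted (2S)-ketone is recovered by chromatography. The fallback comes back to the route at 11, with at most half of the material.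

The aromatic Claisen step (step 4) may give C3 attack, loss of the prenyl group, or abnormal-Claisen and dihydrobenzofuran products. The fallback builds the tertiary allyl group by cross-coupling instead and sets out from 5. Bromination (Br2, AcOH, rt) gives 5-bromo-2,4-dihydroxybenzaldehyde F3. MOMCl/K2CO3 in acetone at reflux gives 5-bromo-2,4-bis(methoxymethoxy)benzaldehyde F4. A branch-selective (γ-selective) Suzuki–Miyaura coupling of F4 with prenylboronic acid pinacol ester then follows, using Pd(OAc)2, a bulky electron-rich phosphine such as 1,1'-bis(di-tert-butylphosphino)ferrocene, and K3PO4 in THF/H2O at 60 °C. It comes back to the route at 9.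

The final deprotection (step 7) may cyclise a phenol onto the neighbouring alkene, or erode the ee, before all four MOM groups are gone. The fallback replaces Brønsted-acid solvolysis by silyl transfer and sets out from 11. TMSOTf and 2,2'-bipyridyl in CH2Cl2 at 0 °C convert the aryl MOM ethers into the tetrakis(trimethylsilyl) ether F5. F5 is hydrolysed with water/THF at neutral pH, and the fallback comes back to the route at 12.

**Further compounds**
F1 | step 6 | racemic 2-[2,4-bis(methoxymethoxy)-5-(2-methylbut-3-en-2-yl)phenyl]-5,7-bis(methoxymethoxy)-8-(3-methylbut-2-en-1-yl)-2,3-dihydro-4H-chromen-4-one | C=CC(C)(C)c1cc(C2CC(=O)c3c(OCOC)cc(OCOC)c(CC=C(C)C)c3O2)c(OCOC)cc1OCOC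
F2 | step 6 | (2R,4R)-2-[2,4-bis(methoxymethoxy)-5-(2-methylbut-3-en-2-yl)phenyl]-5,7-bis(methoxymethoxy)-8-(3-methylbut-2-en-1-yl)-3,4-dihydro-2H-chromen-4-ol (2,4-cis) | C=CC(C)(C)c1cc([C@H]2C[C@@H](O)c3c(OCOC)cc(OCOC)c(CC=C(C)C)c3O2)c(OCOC)cc1OCOC
F3 | step 4 | 5-bromo-2,4-dihydroxybenzaldehyde | O=Cc1cc(Br)c(O)cc1O
F4 | step 4 | 5-bromo-2,4-bis(methoxymethoxy)benzaldehyde | COCOc1cc(OCOC)c(Br)cc1C=O
F5 | step 7 | (2S)-2-[5-(2-methylbut-3-en-2-yl)-2,4-bis(trimethylsilyloxy)phenyl]-8-(3-methylbut-2-en-1-yl)-5,7-bis(trimethylsilyloxy)-2,3-dihydro-4H-chromen-4-one | C=CC(C)(C)c1cc([C@@H]2CC(=O)c3c(O[Si](C)(C)C)cc(O[Si](C)(C)C)c(CC=C(C)C)c3O2)c(O[Si](C)(C)C)cc1O[Si](C)(C)C
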